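**Retrosynthetic overview**

1. Last bond: the aryl ether C–O, by Mitsunobu coupling of commercial umbelliferone with the primary alcohol of the fully built triol ketone; the side-chain carbinol comes unchanged from (R)-linalool.
2. Key disconnection: the cyclohexanone is cut at C(=O)–CH2 and at CH2–C(CH3)(OH). This leaves a five-membered exocyclic enol lactone and a two-carbon unit, used as benzyl acrylate so that a CO2Bn group (later lost as CO2) activates the future α-CH2.
3. Enabling feature: the ring ketone carbon and the tertiary carbinol carbon stand 1,4 to each other across the CMe2 and CH ring atoms. The carbinol oxygen can therefore acylate the ketone carbon as a γ-lactone ring O–C(=O)–CMe2–CH–C(=CH2), in which the carbinol carbon is an enol-ester carbon: its =CH2 becomes the C-methyl, its oxygen is the leaving group of the acyl transfer, and the lactone ring fixes the face of C–C bond formation.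
4. The enol lactone comes from a γ-alkynoic acid (gold-catalysed 5-exo-dig closure). Its CH stereocentre beside CMe2 is made by an Ireland–Claisen rearrangement of an isobutyrate with chirality transfer from a CBS-derived allylic alcohol, reached from linalool by hydroboration, acetonide protection and cross-metathesis.
5. Order of ring formation: 1,3-dioxane (protecting ring), γ-lactone (temporary ring), cyclohexanone (made from the lactone in the key step); the coumarin bicycle is bought and attached last.

Key step: step 10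

Assumption: (R)-(−)-linalool of high enantiomeric purity is used; the β-keto ester from the key step is an inconsequential mixture of epimers (and enol) at the ester-bearing carbon and is written without configuration there.

**Route**

Step 1
Reactants: 1 (R)-(−)-linalool
Product: 3 (3R)-3,7-dimethyloct-6-ene-1,3-diol, via organoborane 2 (not isolated)
Conditions: 9-BBN (1.5 equiv), THF, 0 °C to rt; then NaOH, H2O2, H2O, 0 °C
Reagents that add atoms: 9-BBN, B1C2CCCC1CCC2 (boron is held only in intermediate 2); hydrogen peroxide, OO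
Why: Brown hydroboration–oxidation: the hindered dialkylborane should add anti-Markovnikov to the monosubstituted vinyl group much faster than to the trisubstituted alkene, and the carbinol stereocentre is untouched.

Step 2
Reactants: 3 (3R)-3,7-dimethyloct-6-ene-1,3-diol
Product: 4 (4R)-2,2,4-trimethyl-4-(4-methylpent-3-en-1-yl)-1,3-dioxane
Conditions: 2,2-dimethoxypropane, PPTS (cat.), CH2Cl2, rt
Reagents that add atoms: 2,2-dimethoxypropane, COC(C)(C)OC
Why: Acid-catalysed acetonide formation (transketalisation) closes the 1,3-dioxane across the primary and tertiary hydroxyls and masks both for the base, ozone and radical steps that follow.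

Step 3
Reactants: 4 (4R)-2,2,4-trimethyl-4-(4-methylpent-3-en-1-yl)-1,3-dioxane; 5 but-3-en-2-one
Product: 6 (3E)-6-[(4R)-2,2,4-trimethyl-1,3-dioxan-4-yl]hex-3-en-2-one
Conditions: 5 (4 equiv), second-generation Hoveyda–Grubbs catalyst [RuCl2(H2IMes)(=CH-C6H4-2-O-i-Pr)] (5 mol %), CH2Cl2, 40 °C
Reagents that add atoms: none
Why: Olefin cross-metathesis: the trisubstituted prenyl-type alkene cannot homodimerise and should trade its isopropylidene end for the electron-poor vinyl ketone, the conjugated product forming as the (E)-isomer under thermodynamic control.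

Step 4
Reactants: 6 (3E)-6-[(4R)-2,2,4-trimethyl-1,3-dioxan-4-yl]hex-3-en-2-one
Product: 7 (2R,3E)-6-[(4R)-2,2,4-trimethyl-1,3-dioxan-4-yl]hex-3-en-2-ol
Conditions: (S)-2-methyl-CBS-oxazaborolidine (20 mol %), BH3·SMe2, THF, −30 °C; MeOH quench
Reagents that add atoms: none
Why: Corey–Bakshi–Shibata reduction: the (S)-oxazaborolidine should deliver hydride in a 1,2-sense to the face that gives the (R)-allylic alcohol, the alkenyl group acting as the large and the methyl as the small ketone substituent (reagent control, independent of the remote dioxane centre).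

Step 5
Reactants: 7 (2R,3E)-6-[(4R)-2,2,4-trimethyl-1,3-dioxan-4-yl]hex-3-en-2-ol; 8 2-methylpropanoyl chloride
Product: 9 (2R,3E)-6-[(4R)-2,2,4-trimethyl-1,3-dioxan-4-yl]hex-3-en-2-yl 2-methylpropanoate
Conditions: 8, pyridine, DMAP (cat.), CH2Cl2, 0 °C to rt
Reagents that add atoms: none
Why: Acylation of the secondary allylic alcohol with an acid chloride under nucleophilic catalysis; no stereocentre is formed or touched.

Step 6
Reactants: 9 (2R,3E)-6-[(4R)-2,2,4-trimethyl-1,3-dioxan-4-yl]hex-3-en-2-yl 2-methylpropanoate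
Product: 12 (3S,4E)-2,2-dimethyl-3-{2-[(4R)-2,2,4-trimethyl-1,3-dioxan-4-yl]ethyl}hex-4-enoic acid, via silyl ketene acetal 10 (not isolated), via silyl ester 11 (not isolated)
Conditions: LiN(i-Pr)2, THF, −78 °C; Me3SiCl, −78 °C to 50 °C; pH 4 aqueous work-up
Reagents that add atoms: chlorotrimethylsilane, C[Si](C)(C)Cl (silicon is held only in intermediates 10 and 11)
Why: Ireland–Claisen rearrangement: the symmetric dimethylketene silyl acetal (no enolate geometry to control) should rearrange through a chair transition state with the carbinol methyl pseudo-equatorial, which transfers the (R)-carbinol configuration suprafacially to the new tertiary centre beside the new quaternary CMe2 carbon and leaves an (E)-propenyl group.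

Step 7
Reactants: 12 (3S,4E)-2,2-dimethyl-3-{2-[(4R)-2,2,4-trimethyl-1,3-dioxan-4-yl]ethyl}hex-4-enoic acid
Product: 14 (3R)-3-formyl-2,2-dimethyl-5-[(4R)-2,2,4-trimethyl-1,3-dioxan-4-yl]pentanoic acid, via ozonide 13 (not isolated)
Conditions: O3, CH2Cl2, −78 °C; then Me2S, −78 °C to rt
Reagents that add atoms: ozone, [O-][O+]=O
Why: Ozonolysis with reductive work-up cleaves the only alkene to the aldehyde (expected to sit largely as its cyclic 5-hydroxy lactone form) without touching the stereocentre.

Step 8
Reactants: 14 (3R)-3-formyl-2,2-dimethyl-5-[(4R)-2,2,4-trimethyl-1,3-dioxan-4-yl]pentanoic acid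
Product: 15 (3S)-3-ethynyl-2,2-dimethyl-5-[(4R)-2,2,4-trimethyl-1,3-dioxan-4-yl]pentanoic acid
Conditions: dimethyl (1-diazo-2-oxopropyl)phosphonate, K2CO3 (3.5 equiv), MeOH, 0 °C to rt; pH 4 aqueous work-up
Reagents that add atoms: dimethyl (1-diazo-2-oxopropyl)phosphonate, CC(=O)C(=[N+]=[N-])P(=O)(OC)OC
Why: Seyferth–Gilbert homologation with the Ohira–Bestmann reagent: the base opens the lactol to the carboxylate aldehyde, which is converted through the diazoalkene and alkylidene carbene into the terminal alkyne, and the hindered α-centre beside the quaternary carbon should resist enolisation.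

Step 9
Reactants: 15 (3S)-3-ethynyl-2,2-dimethyl-5-[(4R)-2,2,4-trimethyl-1,3-dioxan-4-yl]pentanoic acid
Product: 16 (4R)-3,3-dimethyl-5-methylidene-4-{2-[(4R)-2,2,4-trimethyl-1,3-dioxan-4-yl]ethyl}oxolan-2-one
Conditions: AuCl (5 mol %), K2CO3 (10 mol %), MeCN, rt
Reagents that add atoms: none
Why: Gold-catalysed cycloisomerisation of a γ-alkynoic acid: monovalent gold activates the alkyne for 5-exo-dig attack of the carboxylate (helped by the gem-dimethyl group), and protodeauration gives the exocyclic enol lactone without touching the adjacent stereocentre.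

Step 10
Reactants: 16 (4R)-3,3-dimethyl-5-methylidene-4-{2-[(4R)-2,2,4-trimethyl-1,3-dioxan-4-yl]ethyl}oxolan-2-one; 17 benzyl prop-2-enoate
Product: 20 benzyl (4R,5S)-5-hydroxy-3,3,5-trimethyl-2-oxo-4-{2-[(4R)-2,2,4-trimethyl-1,3-dioxan-4-yl]ethyl}cyclohexane-1-carboxylate, via lactone radical 18 (not isolated), via ester enolate 19 (not isolated)
Conditions: Fe(acac)3 (30 mol %), Ph(i-PrO)SiH2 (2.5 equiv), 17 (3 equiv), THF, 0 °C to rt; aq. NH4Cl work-up
Reagents that add atoms: none
Why: Proposed new method: an iron hydride formed from Fe(acac)3 and the silane should transfer a hydrogen atom to the CH2 terminus of the enol-lactone alkene of 16 (Markovnikov metal-hydride hydrogen atom transfer), which makes the C-methyl group and the tertiary α-acyloxy radical 18; 18 adds to the β-CH2 of 17 (Giese addition, first new bond, CH2 to carbinol carbon), divalent iron reduces the α-ester radical to enolate 19 (radical–polar crossover), and 19 attacks the lactone carbonyl through a 7-oxabicyclo[2.2.1]heptan-1-olate whose collapse breaks the acyl–oxygen bond (second new bond, ketone carbon to α-carbon), so that the lactone oxygen leaves as the tertiary alkoxide and the β-keto ester enolate of 20 drives the sequence. The closest known reaction types are the iron-hydride reductive cross-coupling of oxygen-substituted donor olefins with acrylates, hydrogen-atom-transfer-initiated radical–polar crossover annulations that end in an aldol step, and the base-mediated Dieckmann transacylation of γ-lactone esters to 4-hydroxy-2-oxocyclohexanecarboxylates; new is the use of an enol lactone as donor and of its own carbonyl as the internal acylating trap. The cyclohexanone ring closes by 6-(enolexo)-exo-trig attack of the enolate carbon on the lactone C=O, and the five-membered lactone ring is opened in the same event. The carbinol stereocentre is set in the Giese step by 1,2-induction: the planar radical at C5 of the lactone is attacked on the face anti to the C4 side chain, which places the new CH2 trans and the methyl cis to that chain in the lactone and therefore the OH cis to the chain in the cyclohexanone, as the target requires, while the CH(CO2Bn) centre is not controlled and is removed in step 11. The step needs Markovnikov hydrogen atom transfer (secured by the 1,1-disubstituted, oxygen-bearing alkene, the only alkene of 16), radical addition to the acrylate instead of simple reduction (excess 17), and acyl transfer faster than enolate protonation (aprotic THF and a silane that needs no alcohol solvent).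

Step 11
Reactants: 20 benzyl (4R,5S)-5-hydroxy-3,3,5-trimethyl-2-oxo-4-{2-[(4R)-2,2,4-trimethyl-1,3-dioxan-4-yl]ethyl}cyclohexane-1-carboxylate
Product: 22 (3R,4S)-4-hydroxy-2,2,4-trimethyl-3-{2-[(4R)-2,2,4-trimethyl-1,3-dioxan-4-yl]ethyl}cyclohexan-1-one, via β-keto acid 21 (not isolated)
Conditions: H2 (1 atm), Pd/C (10% palladium on carbon), EtOAc, rt; then 40 °C
Reagents that add atoms: none
Why: Hydrogenolysis of the benzyl ester on palladium followed by spontaneous decarboxylation of the β-keto acid removes the activating group; both ring stereocentres lie outside the enolisable positions and are kept.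

Step 12
Reactants: 22 (3R,4S)-4-hydroxy-2,2,4-trimethyl-3-{2-[(4R)-2,2,4-trimethyl-1,3-dioxan-4-yl]ethyl}cyclohexan-1-one
Product: 23 (3R,4S)-3-[(3R)-3,5-dihydroxy-3-methylpentyl]-4-hydroxy-2,2,4-trimethylcyclohexan-1-one
Conditions: PPTS (cat.), MeOH, rt
Reagents that add atoms: none
Why: Acid-catalysed transketalisation to methanol (acetonide cleavage) frees the primary and tertiary hydroxyls under conditions mild enough to leave both tertiary alcohols and the ketone intact.

Step 13
Reactants: 23 (3R,4S)-3-[(3R)-3,5-dihydroxy-3-methylpentyl]-4-hydroxy-2,2,4-trimethylcyclohexan-1-one; 24 7-hydroxy-2H-chromen-2-one (umbelliferone)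
Product: 25 7-{[(3R)-3-hydroxy-5-[(1R,6S)-6-hydroxy-2,2,6-trimethyl-3-oxocyclohexyl]-3-methylpentyl]oxy}-2H-chromen-2-one (target)
Conditions: 24, PPh3, DIAD, THF, 0 °C to rt
Reagents that add atoms: none
Why: Mitsunobu etherification: only the primary alcohol forms an alkoxyphosphonium ion that the acidic phenol of umbelliferone displaces, the two tertiary alcohols being too hindered to react, so no stereocentre is involved.

**Compound list**

1 | (R)-(−)-linalool, (3R)-3,7-dimethylocta-1,6-dien-3-ol | CC(C)=CCC[C@@](C)(O)C=C | starting material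
2 | 9-[(3S)-3-hydroxy-3,7-dimethyloct-6-en-1-yl]-9-borabicyclo[3.3.1]nonane | CC(C)=CCC[C@@](C)(O)CCB1C2CCCC1CCC2 | intermediate (not isolated)
3 | (3R)-3,7-dimethyloct-6-ene-1,3-diol | CC(C)=CCC[C@@](C)(O)CCO | intermediate
4 | (4R)-2,2,4-trimethyl-4-(4-methylpent-3-en-1-yl)-1,3-dioxane | CC(C)=CCC[C@@](C)(OC(C)(C)O1)CC1 | intermediate
5 | but-3-en-2-one (methyl vinyl ketone) | CC(=O)C=C | starting material
6 | (3E)-6-[(4R)-2,2,4-trimethyl-1,3-dioxan-4-yl]hex-3-en-2-one | CC(=O)/C=C/CC[C@@](C)(OC(C)(C)O1)CC1 | intermediate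
7 | (2R,3E)-6-[(4R)-2,2,4-trimethyl-1,3-dioxan-4-yl]hex-3-en-2-ol | C[C@@H](O)/C=C/CC[C@@](C)(OC(C)(C)O1)CC1 | intermediate
8 | 2-methylpropanoyl chloride (isobutyryl chloride) | CC(C)C(Cl)=O | starting material
9 | (2R,3E)-6-[(4R)-2,2,4-trimethyl-1,3-dioxan-4-yl]hex-3-en-2-yl 2-methylpropanoate | C[C@@H](OC(=O)C(C)C)/C=C/CC[C@@](C)(OC(C)(C)O1)CC1 | intermediate
10 | trimethyl[(2-methyl-1-{[(2R,3E)-6-[(4R)-2,2,4-trimethyl-1,3-dioxan-4-yl]hex-3-en-2-yl]oxy}prop-1-en-1-yl)oxy]silane (silyl ketene acetal) | CC(C)=C(O[Si](C)(C)C)O[C@H](C)/C=C/CC[C@@](C)(OC(C)(C)O1)CC1 | intermediate (not isolated)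
11 | trimethylsilyl (3S,4E)-2,2-dimethyl-3-{2-[(4R)-2,2,4-trimethyl-1,3-dioxan-4-yl]ethyl}hex-4-enoate | C[Si](C)(C)OC(=O)C(C)(C)[C@H](/C=C/C)CC[C@@](C)(OC(C)(C)O1)CC1 | intermediate (not isolated)
12 | (3S,4E)-2,2-dimethyl-3-{2-[(4R)-2,2,4-trimethyl-1,3-dioxan-4-yl]ethyl}hex-4-enoic acid | OC(=O)C(C)(C)[C@H](/C=C/C)CC[C@@](C)(OC(C)(C)O1)CC1 | intermediate
13 | (3R)-2,2-dimethyl-3-(5-methyl-1,2,4-trioxolan-3-yl)-5-[(4R)-2,2,4-trimethyl-1,3-dioxan-4-yl]pentanoic acid (ozonide, mixture at the trioxolane carbons) | OC(=O)C(C)(C)[C@H](C1OOC(C)O1)CC[C@@](C)(OC(C)(C)O1)CC1 | intermediate (not isolated)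
14 | (3R)-3-formyl-2,2-dimethyl-5-[(4R)-2,2,4-trimethyl-1,3-dioxan-4-yl]pentanoic acid | OC(=O)C(C)(C)[C@H](C=O)CC[C@@](C)(OC(C)(C)O1)CC1 | intermediate
15 | (3S)-3-ethynyl-2,2-dimethyl-5-[(4R)-2,2,4-trimethyl-1,3-dioxan-4-yl]pentanoic acid | OC(=O)C(C)(C)[C@H](C#C)CC[C@@](C)(OC(C)(C)O1)CC1 | intermediate
16 | (4R)-3,3-dimethyl-5-methylidene-4-{2-[(4R)-2,2,4-trimethyl-1,3-dioxan-4-yl]ethyl}oxolan-2-one | O=C1OC(=C)[C@H](CC[C@@](C)(OC(C)(C)O2)CC2)C1(C)C | intermediate
17 | benzyl prop-2-enoate (benzyl acrylate) | C=CC(=O)OCc1ccccc1 | starting material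
18 | (3R)-2,4,4-trimethyl-5-oxo-3-{2-[(4R)-2,2,4-trimethyl-1,3-dioxan-4-yl]ethyl}oxolan-2-yl radical | C[C]1OC(=O)C(C)(C)[C@H]1CC[C@@](C)(OC(C)(C)O2)CC2 | intermediate (not isolated)
19 | enolate of benzyl 3-[(2S,3R)-2,4,4-trimethyl-5-oxo-3-{2-[(4R)-2,2,4-trimethyl-1,3-dioxan-4-yl]ethyl}oxolan-2-yl]propanoate (iron-bound) | [O-]C(OCc1ccccc1)=CC[C@]2(C)OC(=O)C(C)(C)[C@H]2CC[C@@](C)(OC(C)(C)O3)CC3 | intermediate (not isolated)
20 | benzyl (4R,5S)-5-hydroxy-3,3,5-trimethyl-2-oxo-4-{2-[(4R)-2,2,4-trimethyl-1,3-dioxan-4-yl]ethyl}cyclohexane-1-carboxylate | O=C1C(C(=O)OCc2ccccc2)C[C@](C)(O)[C@H](CC[C@@](C)(OC(C)(C)O3)CC3)C1(C)C | intermediate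
21 | (4R,5S)-5-hydroxy-3,3,5-trimethyl-2-oxo-4-{2-[(4R)-2,2,4-trimethyl-1,3-dioxan-4-yl]ethyl}cyclohexane-1-carboxylic acid | O=C1C(C(O)=O)C[C@](C)(O)[C@H](CC[C@@](C)(OC(C)(C)O2)CC2)C1(C)C | intermediate (not isolated)
22 | (3R,4S)-4-hydroxy-2,2,4-trimethyl-3-{2-[(4R)-2,2,4-trimethyl-1,3-dioxan-4-yl]ethyl}cyclohexan-1-one | O=C1CC[C@](C)(O)[C@H](CC[C@@](C)(OC(C)(C)O2)CC2)C1(C)C | intermediate
23 | (3R,4S)-3-[(3R)-3,5-dihydroxy-3-methylpentyl]-4-hydroxy-2,2,4-trimethylcyclohexan-1-one | O=C1CC[C@](C)(O)[C@H](CC[C@@](C)(O)CCO)C1(C)C | intermediate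
24 | 7-hydroxy-2H-chromen-2-one (umbelliferone) | Oc1ccc2ccc(=O)oc2c1 | starting material
25 | 7-{[(3R)-3-hydroxy-5-[(1R,6S)-6-hydroxy-2,2,6-trimethyl-3-oxocyclohexyl]-3-methylpentyl]oxy}-2H-chromen-2-one | CC1(C)C(=O)CC[C@](C)(O)[C@@H]1CC[C@@](C)(O)CCOc1ccc2ccc(=O)oc2c1 | target

**Step count and risks**

Total steps: 13. Longest linear sequence: 13 steps, from linalool 1 to target 25.

Steps most likely to fail:

1. Step 10 (Proposed new method). The ester enolate may be protonated or O-silylated before it acylates the lactone carbonyl, so that the sequence stops after the first C–C bond; the enol lactone may also prove a sluggish hydrogen-atom acceptor. The fallback sets out from 16 and 17 and separates the two bond formations into two known reactions. The iron-hydride reductive olefin cross-coupling under its usual protic conditions (Fe(acac)3, PhSiH3, EtOH/ethylene glycol, 60 °C), where the enolate is simply protonated, should give the γ-lactone benzyl ester F1 with the same anti selectivity. A separate Dieckmann-type transacylation of F1 (KOt-Bu, THF, 0 °C), the known ring-opening closure of γ-lactone esters to 4-hydroxy-2-oxocyclohexanecarboxylates, then comes back to the route at 20.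

2. Step 8. Epimerisation of the formyl-bearing stereocentre under carbonate in methanol, or incomplete reaction of the lactol form, would erode or stall the homologation. The fallback leaves the aldehyde route altogether and sets out from 12. Ethenolysis (ethylene, second-generation Grubbs catalyst [RuCl2(H2IMes)(PCy3)(=CHPh)], CH2Cl2) should trim the propenyl group to give the vinyl acid F2. Iodolactonisation (I2, NaHCO3, MeCN/H2O) should then give the iodomethyl lactone F3, and dehydroiodination (DBU, toluene, rt to 60 °C), whose only β-hydrogen sits on the oxygen-bearing ring carbon, comes back at 16 without steps 7 to 9.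

3. Step 3. Slow cross-metathesis of the trisubstituted alkene, or catalyst decomposition in the presence of excess enone, would leave 4 unconverted. The fallback sets out from 4: ozonolysis (O3, CH2Cl2, −78 °C; Me2S) should give the aldehyde F4, and Wittig olefination with the stabilised ylide 1-(triphenylphosphoranylidene)propan-2-one (CH2Cl2, rt to reflux), which is (E)-selective, comes back at 6.

**Further compounds**

F1 | step 10 | benzyl 3-[(2S,3R)-2,4,4-trimethyl-5-oxo-3-{2-[(4R)-2,2,4-trimethyl-1,3-dioxan-4-yl]ethyl}oxolan-2-yl]propanoate | O=C(CC[C@]1(C)OC(=O)C(C)(C)[C@H]1CC[C@@](C)(OC(C)(C)O2)CC2)OCc1ccccc1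
F2 | step 8 | (3S)-3-ethenyl-2,2-dimethyl-5-[(4R)-2,2,4-trimethyl-1,3-dioxan-4-yl]pentanoic acid | OC(=O)C(C)(C)[C@H](C=C)CC[C@@](C)(OC(C)(C)O1)CC1
F3 | step 8 | (4R)-5-(iodomethyl)-3,3-dimethyl-4-{2-[(4R)-2,2,4-trimethyl-1,3-dioxan-4-yl]ethyl}oxolan-2-one (mixture at C5) | ICC1OC(=O)C(C)(C)[C@H]1CC[C@@](C)(OC(C)(C)O2)CC2
F4 | step 3 | 3-[(4R)-2,2,4-trimethyl-1,3-dioxan-4-yl]propanal | O=CCC[C@@](C)(OC(C)(C)O1)CC1
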